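(The runs were computed with constants of no real substance.)

Read north and east at 3.00 min, the time of the flask's reading, and decide how much partner to charge.

in all of them: left-handed substrate 0.068 M; right-handed substrate 0.068 M

| charge | partner | precatalyst | remark | time |
|---|---|---|---|---|
| north | 0.020 M | 1 mM | run made earlier |  |
| east | 0.082 M | 1 mM | run made earlier |  |
| flask | 0.0408 M | 1.0 mM |  | 3.0 min |

| run | time / min | left-handed substrate / % | right-handed substrate / % | left-handed product / % |
|---|---|---|---|---|
| north | 0.200 | 51.6 | 50.1 | 1.3 |
| north | 0.667 | 48.3 | 49.1 | 0.3 |
| north | 1.00 | 48.2 | 49.4 | 0.3 |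
| north | 1.50 | 46.7 | 48.5 | 2.9 |
| north | 2.50 | 44.6 | 50.1 | 4.2 |
| north | 3.00 | 43.7 | 48.3 | 1.9 |
| east | 0.500 | 43.6 | 49.3 | 4.1 |
| east | 1.00 | 37.9 | 46.3 | 7.5 |
| east | 1.50 | 31.1 | 45.2 | 12.1 |
| east | 2.00 | 25.7 | 45.0 | 12.4 |
| east | 2.50 | 26.7 | 44.3 | 14.8 |
| east | 3.00 | 24.2 | 43.5 | 16.8 |

(each reading ± 1 percentage point)

- free catalyst is single-handed; left-handed substrate and right-handed substrate are mirror images of each other, charged as a racemate, each of them at the stated concentration
- on the list of suspects stand: free catalyst + left-handed substrate <-> catalyst intermediate A; free catalyst + right-handed substrate <-> catalyst intermediate B; partner + catalyst intermediate A -> free catalyst + left-handed product; partner + catalyst intermediate B -> free catalyst + right-handed product; left-handed product <-> right-handed product; partner + precatalyst -> free catalyst + spent reagent; partner <-> dormant form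
- an excess is below zero if the other one leads

* part of the left-handed substrate and right-handed substrate charged together that has reacted at 3.0 min
* excess of left-handed product over right-handed product in the product at 3.0 min
* excess of right-handed substrate over left-handed substrate among what is left of the two at 3.0 min

Count the substrate reacted at that time, as read and with the readings' scatter: north 8.00 %, east 32.3 %. Turn each into molar terms and divide by c(partner) charged: north gives 54.4 %, east 53.6 %. Carry their mean, 54.0 %, as the partner yield, the substrate reacted at that time per partner charged. Use it with the substrate and precatalyst charges of these runs held, as the flask holds them. Partner is the limiting reagent in the flask, with c(partner) at 0.0408 M below the 0.136 M of substrate charged. That charge also lies between the two ends, so join them with the one yield: the flask should reach 16.2 %, twice north's conversion and less than east's. Charge the flask as written.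

The forecast, reckoned separately by stepping through the run, gives c 16.5 %, a little above my 16.2 %, with eP 5 % and eS 12.3 %, on this ground: “Rate scales roughly first order in partner”.

The flask gives c 16.5 %, eP 3.97 % and eS 14.5 %, so its own partner yield is 55.1 %. free catalyst + left-handed substrate ⇌ catalyst intermediate A (K = 95.0 L mol⁻¹, k = 81.0 L mol⁻¹ s⁻¹); free catalyst + right-handed substrate ⇌ catalyst intermediate B (K = 80.0 L mol⁻¹, k = 260 L mol⁻¹ s⁻¹); partner + catalyst intermediate A → free catalyst + left-handed product (k = 60.0 L mol⁻¹ s⁻¹); partner + catalyst intermediate B → free catalyst + right-handed product (k = 4.40 L mol⁻¹ s⁻¹); left-handed product ⇌ right-handed product (k = 0.0350 s⁻¹); partner + precatalyst → free catalyst + spent reagent (k = 0.450 L mol⁻¹ s⁻¹); partner ⇌ dormant form (K = 1.80, k = 0.0120 s⁻¹)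

At 3.00 min the flask holds 10 % of its partner free and 34.6 % of the charge as dormant form. Apply the carried yield to a neighbour flask with c(partner) at 0.069 M: it predicts 27.4 %. That neighbour reaches 29.0 %, a partner yield of 57.2 %, with 9.58 % of its partner left free.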